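The route rests on cutting two bonds of the dihydrofuran ring fused to ring A: O1–C2 and the bond from C3 to its exocyclic carbon. C2 and C3 are then the alkene carbons of an (E)-stilbene whose ring A carries a free phenol ortho to the double bond. One palladium-catalysed oxidative operation adds that oxygen to C2 and carbon monoxide, as a methyl ester, to C3. It closes the five-membered ring and fixes C2 through a chiral bis(oxazoline) and C3 by equilibration to trans. The precursor already holds the C7 methoxy group, the C5 acrylate and a pivalate-masked syringyl ring, so one hydride reduction completes the target.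

Key step: step 5

Numbering: atom labels follow 2,3-dihydro-1-benzofuran numbering; ring A is the benzo ring and ring B the syringyl ring on C2.

Remark: the sense of induction of the bis(oxazoline) in this cyclisation cannot be derived from a model, so of the two commercial ligand antipodes the one that furnishes the (2S) series in a first analytical run is to be used.

Step 1
Reactants: 1 syringaldehyde; 2 pivaloyl chloride
Product: 3 4-formyl-2,6-dimethoxyphenyl pivalate
Conditions: PivCl (1.3 equiv), Et3N, DMAP (10 mol %), CH2Cl2, 0 → 40 °C
Reagents that add atoms: pivaloyl chloride, CC(C)(C)C(=O)Cl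
Why: DMAP-catalysed O-acylation of the phenol by the acid chloride is a standard esterification that leaves the aldehyde untouched, and the bulky ester is chosen because it later resists the ylide, the amine bases and methanol.

Step 2
Reactants: 3 4-formyl-2,6-dimethoxyphenyl pivalate; 4 methyltriphenylphosphonium bromide
Product: 6 4-ethenyl-2,6-dimethoxyphenyl pivalate, via methylenetriphenylphosphorane 5 (not isolated)
Conditions: Ph3PCH3Br (1.3 equiv), KOt-Bu (1.2 equiv), THF, 0 °C, then 3, 0 °C → rt
Reagents that add atoms: methyltriphenylphosphonium bromide, C[P+](c1ccccc1)(c1ccccc1)c1ccccc1.[Br-]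
Why: Wittig methylenation of an aromatic aldehyde, in which the non-stabilised ylide (made with a slight deficit of base) adds to the formyl group far faster than to the pivalate carbonyl, which is shielded by the tert-butyl group and the two flanking methoxy groups.

Step 3
Reactants: 7 5-iodovanillin; 8 methyl (triphenylphosphoranylidene)acetate
Product: 9 methyl (E)-3-(4-hydroxy-3-iodo-5-methoxyphenyl)prop-2-enoate
Conditions: Ph3P=CHCO2Me (1.4 equiv), toluene, 90 °C
Reagents that add atoms: methyl (triphenylphosphoranylidene)acetate, COC(=O)C=P(c1ccccc1)(c1ccccc1)c1ccccc1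
Why: Wittig olefination with a stabilised ylide needs no added base, so the free phenol is tolerated where a phosphonate anion would first be spent on deprotonating it, and the stabilised ylide gives the (E)-cinnamate.

Step 4
Reactants: 9 methyl (E)-3-(4-hydroxy-3-iodo-5-methoxyphenyl)prop-2-enoate; 6 4-ethenyl-2,6-dimethoxyphenyl pivalate
Product: 10 methyl (E)-3-[3-[(E)-2-[3,5-dimethoxy-4-(pivaloyloxy)phenyl]ethenyl]-4-hydroxy-5-methoxyphenyl]prop-2-enoate
Conditions: Pd(OAc)2 (5 mol %), P(o-tol)3 (10 mol %), Et3N, DMF, 90 °C
Reagents that add atoms: none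
Why: Mizoroki–Heck reaction in which zerovalent palladium inserts into the C–I bond (easy for an iodide even next to a phenol), the terminal styrene inserts at its unsubstituted carbon and syn β-hydride elimination gives the (E)-stilbene, while the 1,2-disubstituted cinnamate alkene inserts much more slowly and the pivalate is inert to Et3N.

Step 5
Reactants: 10 methyl (E)-3-[3-[(E)-2-[3,5-dimethoxy-4-(pivaloyloxy)phenyl]ethenyl]-4-hydroxy-5-methoxyphenyl]prop-2-enoate; 11 carbon monoxide; 12 methanol
Product: 14 methyl (2S,3S)-trans-2-[3,5-dimethoxy-4-(pivaloyloxy)phenyl]-7-methoxy-5-[(E)-3-methoxy-3-oxoprop-1-enyl]-2,3-dihydro-1-benzofuran-3-carboxylate, via cis ester 13 (not isolated)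
Conditions: Pd(OCOCF3)2 (10 mol %), Ph-box [2,2'-(propane-2,2-diyl)bis(4-phenyl-4,5-dihydrooxazole)] (12 mol %, whichever enantiomer leads to the (2S) series), p-benzoquinone (2 equiv), CO (5 bar), MeOH/CH2Cl2 1:1, 25 °C, no chloride; filter through silica, evaporate; then DBU (0.3 equiv), CH2Cl2, 25 °C
Reagents that add atoms: carbon monoxide, [C-]#[O+]; methanol, CO
Why: Proposed new method: divalent palladium carrying the bis(oxazoline) binds the ring A phenoxide and the stilbene double bond, O1 adds to C2 while the metal moves to C3 as an η3-benzyl species, CO inserts into the C3–Pd bond with retention, methanol cleaves the acylpalladium to the methyl ester, and p-benzoquinone takes zerovalent palladium back to the divalent state. The closest known reaction types are the enantioselective Wacker-type cyclisation–methoxycarbonylation of alkenylphenols, which closes in the exo mode, and the oxidative carbonylative cyclisation of 2-alkynylphenols to benzofuran-3-carboxylates; an endo closure onto an alkene that ends in CO capture at the ring carbon has not been shown. The dihydrofuran closes in the 5-endo-trig mode, the only mode open to a phenol placed ortho to the double bond (the 4-exo alternative is not viable). C2 is set by the ligand, which chooses the alkene face in the oxypalladation; under chloride-free conditions O and Pd are expected to add syn across the (E)-alkene, so after retentive CO insertion C3 first carries its ester cis to the C2 aryl group (13), and DBU then inverts this doubly activated centre to the more stable trans arrangement under control of C2. The step needs CO capture at C3 to win over β-hydride loss to the 2-arylbenzofuran, which the substrate and catalyst secure because the only β-hydrogen, H–C2, lies anti to palladium in the syn adduct and because CO together with the chelating ligand leaves no free cis site. It also needs site selectivity, which rests on the acrylate alkene being electron-poor and out of reach of any nucleophile, on methyl esters that match the solvent, and on the pivalate, which shields the syringyl ring from oxidation to a quinone methide and keeps C2 fixed during the DBU stage.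

Step 6
Reactants: 14 methyl (2S,3S)-trans-2-[3,5-dimethoxy-4-(pivaloyloxy)phenyl]-7-methoxy-5-[(E)-3-methoxy-3-oxoprop-1-enyl]-2,3-dihydro-1-benzofuran-3-carboxylate
Product: 15 4-[(2S,3R)-3-(hydroxymethyl)-5-[(E)-3-hydroxyprop-1-enyl]-7-methoxy-2,3-dihydro-1-benzofuran-2-yl]-2,6-dimethoxyphenol
Conditions: i-Bu2AlH (8 equiv), CH2Cl2/toluene, −78 → 0 °C; aq. potassium sodium tartrate (KNaC4H4O6)
Reagents that add atoms: none
Why: Hydride reduction with i-Bu2AlH takes the saturated and the conjugated methyl ester to primary alcohols (1,2-reduction of the enoate) at −78 °C and cleaves the aryl pivalate on warming, so the free phenoxide never coexists with an epimerisable C3 ester; C2 and C3 keep their spatial arrangement, and the C3 descriptor changes from S to R only because CH2OH ranks below C2 whereas CO2Me ranked above it.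

Compound list
1 | syringaldehyde (4-hydroxy-3,5-dimethoxybenzaldehyde) | COc1cc(C=O)cc(OC)c1O | starting material
2 | pivaloyl chloride | CC(C)(C)C(=O)Cl | starting material
3 | 4-formyl-2,6-dimethoxyphenyl pivalate | COc1cc(C=O)cc(OC)c1OC(=O)C(C)(C)C | intermediate
4 | methyltriphenylphosphonium bromide | C[P+](c1ccccc1)(c1ccccc1)c1ccccc1.[Br-] | starting material
5 | methylenetriphenylphosphorane | C=P(c1ccccc1)(c1ccccc1)c1ccccc1 | intermediate
6 | 4-ethenyl-2,6-dimethoxyphenyl pivalate | C=Cc1cc(OC)c(OC(=O)C(C)(C)C)c(OC)c1 | intermediate
7 | 5-iodovanillin (4-hydroxy-3-iodo-5-methoxybenzaldehyde) | COc1cc(C=O)cc(I)c1O | starting material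
8 | methyl (triphenylphosphoranylidene)acetate | COC(=O)C=P(c1ccccc1)(c1ccccc1)c1ccccc1 | starting material
9 | methyl (E)-3-(4-hydroxy-3-iodo-5-methoxyphenyl)prop-2-enoate | COC(=O)/C=C/c1cc(OC)c(O)c(I)c1 | intermediate
10 | methyl (E)-3-[3-[(E)-2-[3,5-dimethoxy-4-(pivaloyloxy)phenyl]ethenyl]-4-hydroxy-5-methoxyphenyl]prop-2-enoate | COC(=O)/C=C/c1cc(OC)c(O)c(/C=C/c2cc(OC)c(OC(=O)C(C)(C)C)c(OC)c2)c1 | intermediate
11 | carbon monoxide | [C-]#[O+] | starting material
12 | methanol | CO | starting material
13 | methyl (2S,3R)-cis-2-[3,5-dimethoxy-4-(pivaloyloxy)phenyl]-7-methoxy-5-[(E)-3-methoxy-3-oxoprop-1-enyl]-2,3-dihydro-1-benzofuran-3-carboxylate | COc1cc([C@H]2Oc3c(OC)cc(/C=C/C(=O)OC)cc3[C@H]2C(=O)OC)cc(OC)c1OC(=O)C(C)(C)C | intermediate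
14 | methyl (2S,3S)-trans-2-[3,5-dimethoxy-4-(pivaloyloxy)phenyl]-7-methoxy-5-[(E)-3-methoxy-3-oxoprop-1-enyl]-2,3-dihydro-1-benzofuran-3-carboxylate | COc1cc([C@H]2Oc3c(OC)cc(/C=C/C(=O)OC)cc3[C@@H]2C(=O)OC)cc(OC)c1OC(=O)C(C)(C)C | intermediate
15 | 4-[(2S,3R)-3-(hydroxymethyl)-5-[(E)-3-hydroxyprop-1-enyl]-7-methoxy-2,3-dihydro-1-benzofuran-2-yl]-2,6-dimethoxyphenol (trans) | COc1cc([C@H]2Oc3c(OC)cc(/C=C/CO)cc3[C@@H]2CO)cc(OC)c1O | target

Total step count: 6
Longest linear sequence: 5 steps (steps 1, 2, 4, 5 and 6)

Steps most likely to fail

Step 5 (the labelled step).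
- What may go wrong: the strained 5-endo addition of the phenoxide may be too slow, so that the catalyst is consumed by background oxidative carbonylation of methanol or reduced by CO to palladium metal.
- If addition runs anti instead of syn, a syn β-hydrogen becomes available and aromatisation to the benzofuran may win.
- Enantioface selection may be poor, or split between syn and anti pathways that deliver opposite C2 configurations.
- Fallback (known chemistry): enantioselective rhodium-carbenoid C–H insertion, setting out from 3 and 9 and coming back at 13. Aldehyde 3 would be reduced (NaBH4, MeOH/THF, 0 °C) to 4-(hydroxymethyl)-2,6-dimethoxyphenyl pivalate F1. Mitsunobu etherification of phenol 9 with this alcohol (PPh3, DIAD, THF) would give methyl (E)-3-[4-[[3,5-dimethoxy-4-(pivaloyloxy)phenyl]methoxy]-3-iodo-5-methoxyphenyl]prop-2-enoate F2. Palladium-catalysed coupling of the aryl iodide with the Reformatsky reagent BrZnCH2CO2Me (Pd(P(t-Bu)3)2, THF, 25 °C) would give methyl (E)-3-[4-[[3,5-dimethoxy-4-(pivaloyloxy)phenyl]methoxy]-3-methoxy-5-(2-methoxy-2-oxoethyl)phenyl]prop-2-enoate F3. Diazo transfer (4-acetamidobenzenesulfonyl azide, DBU, MeCN) would give methyl (E)-3-[3-(1-diazo-2-methoxy-2-oxoethyl)-4-[[3,5-dimethoxy-4-(pivaloyloxy)phenyl]methoxy]-5-methoxyphenyl]prop-2-enoate F4. Treating this with dirhodium tetrakis[N-phthaloyl-(R)-tert-leucinate], Rh2(R-PTTL)4, in toluene at −60 °C should bring about 1,5-insertion of the carbenoid into the benzylic C–H bond of the ether. This is an established enantioselective entry to cis-2-aryl-2,3-dihydrobenzofuran-3-carboxylates, with the catalyst antipode chosen for the (2S) series, and it would give cis ester 13. The DBU stage of step 5 then leads to 14.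

Step 4.
- What may go wrong: turnover may stall because the ortho-iodophenoxide binds palladium, the electron-rich styrene may oligomerise at the reaction temperature, or arylation may spill over to the cinnamate double bond of 9.
- Fallback: a Suzuki–Miyaura coupling that needs no free styrene and no carbopalladation, setting out from 3 and 9 and coming back at 10. Boron–Wittig olefination of aldehyde 3 with lithiated bis[(pinacolato)boryl]methane (CH2(Bpin)2, lithium 2,2,6,6-tetramethylpiperidide, THF, −78 °C → rt) would give 2,6-dimethoxy-4-[(E)-2-(4,4,5,5-tetramethyl-1,3,2-dioxaborolan-2-yl)ethenyl]phenyl pivalate F5. Coupling of this alkenylboronate with iodide 9 (PdCl2(dppf), K3PO4, THF/H2O, 60 °C) should give stilbene 10 with retention of the (E) geometry.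

Step 6.
- What may go wrong: reductive cleavage of the hindered pivalate may be incomplete unless the mixture is warmed. The aluminium phenoxide formed on warming may then assist opening of the C2–O1 bond through a quinone methide before work-up.
- Fallback: separation of reduction and deprotection, setting out from 14 and coming back at 15. Reduction with i-Bu2AlH (4.5 equiv, toluene, −78 °C only) should stop at 4-[(2S,3R)-3-(hydroxymethyl)-5-[(E)-3-hydroxyprop-1-enyl]-7-methoxy-2,3-dihydro-1-benzofuran-2-yl]-2,6-dimethoxyphenyl pivalate F6. The aryl ester would then be removed by methanolysis (K2CO3, MeOH, 0 °C → rt) to give 15. C3 no longer bears an acidic hydrogen at that stage, so base cannot erode the configuration.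

Further compounds
F1 | step 5 | 4-(hydroxymethyl)-2,6-dimethoxyphenyl pivalate | COc1cc(CO)cc(OC)c1OC(=O)C(C)(C)C
F2 | step 5 | methyl (E)-3-[4-[[3,5-dimethoxy-4-(pivaloyloxy)phenyl]methoxy]-3-iodo-5-methoxyphenyl]prop-2-enoate | COC(=O)/C=C/c1cc(OC)c(OCc2cc(OC)c(OC(=O)C(C)(C)C)c(OC)c2)c(I)c1
F3 | step 5 | methyl (E)-3-[4-[[3,5-dimethoxy-4-(pivaloyloxy)phenyl]methoxy]-3-methoxy-5-(2-methoxy-2-oxoethyl)phenyl]prop-2-enoate | COC(=O)/C=C/c1cc(OC)c(OCc2cc(OC)c(OC(=O)C(C)(C)C)c(OC)c2)c(CC(=O)OC)c1
F4 | step 5 | methyl (E)-3-[3-(1-diazo-2-methoxy-2-oxoethyl)-4-[[3,5-dimethoxy-4-(pivaloyloxy)phenyl]methoxy]-5-methoxyphenyl]prop-2-enoate | COC(=O)/C=C/c1cc(OC)c(OCc2cc(OC)c(OC(=O)C(C)(C)C)c(OC)c2)c(C(=[N+]=[N-])C(=O)OC)c1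
F5 | step 4 | 2,6-dimethoxy-4-[(E)-2-(4,4,5,5-tetramethyl-1,3,2-dioxaborolan-2-yl)ethenyl]phenyl pivalate | COc1cc(/C=C/B2OC(C)(C)C(C)(C)O2)cc(OC)c1OC(=O)C(C)(C)C
F6 | step 6 | 4-[(2S,3R)-3-(hydroxymethyl)-5-[(E)-3-hydroxyprop-1-enyl]-7-methoxy-2,3-dihydro-1-benzofuran-2-yl]-2,6-dimethoxyphenyl pivalate | COc1cc([C@H]2Oc3c(OC)cc(/C=C/CO)cc3[C@@H]2CO)cc(OC)c1OC(=O)C(C)(C)C
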